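## Retrosynthetic overview

1. The target is the C7–C5' biaryl dimer of one monomer, (1S,4R)-8-hydroxycalamenene. The biaryl bond is cut first (Suzuki–Miyaura coupling of a C7 boronic acid and a C5 bromide, both from the same O-methyl monomer), and the two methyl ethers are cleaved last.
2. Feature used: in each tetralin unit C1 is a benzylic CH(CH3) stereocentre on arene carbon C8a. Its bond to C2 belongs to the saturated ring, and the C2–C3–C4 chain hangs from the adjacent arene carbon C4a with the isopropyl centre C4 already on it.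
3. Key disconnection C1–C2: C2 moves from boron to a lithiated C1 carbamate inside a seven-membered cyclic boronate, which contracts to the six-membered carbocycle. The C1–B bond that remains is then exchanged for C1–H with retention.
4. The open-chain precursor comes from 3,5-dimethoxytoluene (acetylation between the methoxy groups, mono-demethylation, triflation). C1 is set by oxazaborolidine-catalysed ketone reduction, C4 by copper–carbene-catalysed SN2' arylation of an isopropyl-substituted allyl phosphate, and boron is added by hydroboration.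
5. Ring order: the arene rings are bought, the saturated ring of the monomer is closed once (key step), and two portions of the monomer are then joined.

Key step: step 11

Remark on locants: tetralin numbering is used throughout (C1 methyl, C4 isopropyl, C6 methyl, C8 oxygen). Primed locants belong to the unit joined through C5'.

Assumption on the axis: the given structure defines no configuration for the tetra-ortho-substituted C7–C5' axis, so it is left uncontrolled. Any stable atropisomers would be separated by chromatography at the coupled bis(methyl ether) or at the target.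

Remark on step 9: the enantiomer of the ligand is chosen to give the required C4 configuration. The sense would be checked on a simple arylboronate, and both antipodes are equally available from 1,2-diphenylethylenediamine.

## Route

Step 1
Reactants: 1 3,5-dimethoxytoluene; 2 N-methoxy-N-methylacetamide
Product: 4 1-(2,6-dimethoxy-4-methylphenyl)ethanone, via 2,6-dimethoxy-4-methylphenyllithium 3 (not isolated)
Conditions: nBuLi (1.1 equiv), THF, 0 °C to rt, 2 h; then 2, −78 °C to rt; H2O
Reagents that add atoms: none
Why: Directed ortho-metalation occurs at the one position flanked by both methoxy groups, and acylation by the N-methoxy-N-methylamide stops at the ketone because the chelated tetrahedral adduct survives until work-up.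

Step 2
Reactants: 4 1-(2,6-dimethoxy-4-methylphenyl)ethanone
Product: 5 1-(2-hydroxy-6-methoxy-4-methylphenyl)ethanone
Conditions: BCl3 (1.1 equiv), CH2Cl2, −78 to 0 °C; H2O
Reagents that add atoms: none
Why: In this chelation-assisted aryl ether cleavage, BCl3 bound to the ketone oxygen cleaves one adjacent methyl ether and the resulting six-membered boron chelate blocks cleavage of the second (the two ethers are equivalent, so there is no regiochemical issue).

Step 3
Reactants: 5 1-(2-hydroxy-6-methoxy-4-methylphenyl)ethanone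
Product: 6 2-acetyl-3-methoxy-5-methylphenyl trifluoromethanesulfonate
Conditions: Tf2O (1.2 equiv), pyridine, CH2Cl2, 0 °C
Reagents that add atoms: trifluoromethanesulfonic anhydride O=S(=O)(OS(=O)(=O)C(F)(F)F)C(F)(F)F
Why: Standard O-sulfonylation of a phenol turns the oxygen on the future C4a into a cross-coupling handle.

Step 4
Reactants: 6 2-acetyl-3-methoxy-5-methylphenyl trifluoromethanesulfonate
Product: 7 2-[(S)-1-hydroxyethyl]-3-methoxy-5-methylphenyl trifluoromethanesulfonate
Conditions: (R)-1-methyl-3,3-diphenyltetrahydro-1H,3H-pyrrolo[1,2-c][1,3,2]oxazaborole (15 mol %), BH3·SMe2 (1.0 equiv), THF, −20 to 0 °C; MeOH, then H2O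
Reagents that add atoms: none
Why: In this Corey–Bakshi–Shibata reduction the doubly ortho-substituted aryl group is the large substituent and methyl the small one, so the (R)-catalyst should deliver hydride to the face giving the (S)-carbinol, the centre that later dictates C1.

Step 5
Reactants: 7 2-[(S)-1-hydroxyethyl]-3-methoxy-5-methylphenyl trifluoromethanesulfonate
Product: 8 (S)-1-[2-methoxy-4-methyl-6-(trifluoromethylsulfonyloxy)phenyl]ethyl N,N-diisopropylcarbamate
Conditions: iPr2NCOCl (1.5 equiv), Et3N (2 equiv), DMAP (0.2 equiv), toluene, 110 °C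
Reagents that add atoms: N,N-diisopropylcarbamoyl chloride CC(C)N(C(C)C)C(=O)Cl
Why: O-Carbamoylation under amine-base conditions leaves the C–O bond of the stereocentre untouched, and avoiding a free alkoxide prevents transfer of the neighbouring triflyl group.

Step 6
Reactants: 8 (S)-1-[2-methoxy-4-methyl-6-(trifluoromethylsulfonyloxy)phenyl]ethyl N,N-diisopropylcarbamate
Product: 9 (S)-1-[2-(5,5-dimethyl-1,3,2-dioxaborinan-2-yl)-6-methoxy-4-methylphenyl]ethyl N,N-diisopropylcarbamate
Conditions: bis(neopentyl glycolato)diboron (1.3 equiv), PdCl2(dppf) (5 mol %), KOAc (3 equiv), 1,4-dioxane, 90 °C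
Reagents that add atoms: bis(neopentyl glycolato)diboron CC1(C)COB(OC1)B1OCC(C)(C)CO1
Why: Miyaura borylation of an aryl triflate uses only acetate as base, which the carbamate tolerates, and the neopentyl glycol ester is chosen because it should transmetalate to a copper alkoxide more readily than a pinacol ester.

Step 7
Reactants: 10 ethyl (E)-4-methylpent-2-enoate
Product: 11 (E)-4-methylpent-2-en-1-ol
Conditions: iBu2AlH (2.2 equiv), CH2Cl2, −78 to 0 °C; aq. potassium sodium tartrate
Reagents that add atoms: none
Why: 1,2-Reduction of an α,β-unsaturated ester with a dialkylaluminium hydride gives the allylic alcohol with the (E)-geometry intact.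

Step 8
Reactants: 11 (E)-4-methylpent-2-en-1-ol
Product: 12 diethyl (E)-4-methylpent-2-en-1-yl phosphate
Conditions: ClP(O)(OEt)2 (1.2 equiv), pyridine, DMAP (cat.), CH2Cl2, 0 °C to rt
Reagents that add atoms: diethyl chlorophosphate CCOP(=O)(Cl)OCC
Why: O-Phosphorylation of a primary allylic alcohol installs the leaving group needed for copper-catalysed allylic substitution.

Step 9
Reactants: 9 (S)-1-[2-(5,5-dimethyl-1,3,2-dioxaborinan-2-yl)-6-methoxy-4-methylphenyl]ethyl N,N-diisopropylcarbamate; 12 diethyl (E)-4-methylpent-2-en-1-yl phosphate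
Product: 13 (S)-1-{2-methoxy-4-methyl-6-[(S)-4-methylpent-1-en-3-yl]phenyl}ethyl N,N-diisopropylcarbamate
Conditions: CuCl (10 mol %), trans-1-(2-hydroxyphenyl)-3-mesityl-4,5-diphenyl-4,5-dihydro-1H-imidazol-3-ium chloride (11 mol %, as whichever enantiomer delivers (S)-C4 in 13), NaOMe (2 equiv), THF, 30–40 °C
Reagents that add atoms: none
Why: In this copper–N-heterocyclic-carbene-catalysed enantioselective allylic substitution with an arylboronate, methoxide-mediated boron-to-copper transmetalation and SN2' attack at the isopropyl-bearing alkene carbon give the branched product, the chiral carbene (catalyst control) sets C4, and any minor C4 epimer is a diastereomer removable by chromatography.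

Step 10
Reactants: 13 (S)-1-{2-methoxy-4-methyl-6-[(S)-4-methylpent-1-en-3-yl]phenyl}ethyl N,N-diisopropylcarbamate; 14 pinacolborane
Product: 15 (S)-1-{2-methoxy-4-methyl-6-[(R)-4-methyl-1-(4,4,5,5-tetramethyl-1,3,2-dioxaborolan-2-yl)pentan-3-yl]phenyl}ethyl N,N-diisopropylcarbamate
Conditions: 14 (1.3 equiv), [Ir(cod)Cl]2 (1.5 mol %), dppm (3 mol %), CH2Cl2, rt
Reagents that add atoms: none
Why: Iridium-catalysed hydroboration of a monosubstituted alkene with pinacolborane is anti-Markovnikov, so boron lands on the terminal carbon (future C2), and the C4 descriptor changes from S to R only through the change in substituent priorities.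

Step 11
Reactants: 15 (S)-1-{2-methoxy-4-methyl-6-[(R)-4-methyl-1-(4,4,5,5-tetramethyl-1,3,2-dioxaborolan-2-yl)pentan-3-yl]phenyl}ethyl N,N-diisopropylcarbamate
Product: 18 2-[(1S,4R)-4-isopropyl-8-methoxy-1,6-dimethyl-1,2,3,4-tetrahydronaphthalen-1-yl]-4,4,5,5-tetramethyl-1,3,2-dioxaborolane, via lithiated carbamate 16 (not isolated), via cyclic boronate complex 17 (not isolated)
Conditions: LiN(iPr)2 (1.3 equiv, added over 1 h), Et2O (0.01 M), −20 °C, 2 h; then rt to 35 °C, 12 h
Reagents that add atoms: none
Why: Proposed new method: LiN(iPr)2, which binds to the pinacol boronate only reversibly, should remove the carbamate-activated benzylic C1–H with retention to give 16, and the tethered boron should capture this carbanion at once on its lithium-bearing face to give the seven-membered cyclic boronate complex 17. On warming, the endocyclic B–C2 bond, lying antiperiplanar to a pseudo-equatorial C1–O bond, should migrate to C1 with inversion and expel lithium N,N-diisopropylcarbamate. The ring C1–C2–C3–C4–C4a–C8a is thus closed in two stages, carbanion-to-boron capture and then ring contraction by a 1,2-metallate shift, leaving boron exocyclic on C1. The closest known reaction type is the intermolecular lithiation–borylation of enantioenriched secondary benzylic carbamates with boronic esters under in situ conditions, where a lithium amide is added to a mixture of both partners near −20 °C; the new elements are that both partners sit in one molecule and that the migration closes a ring. The new quaternary C1 centre is fixed as (S) by the (S)-carbinol carbon through the sequence retention, retention, inversion, while C4 only influences which conformer of 17 is populated. The step needs C–H removal rather than irreversible attack at boron, intramolecular rather than intermolecular borylation, and carbon rather than oxygen migration; these are secured by the hindered non-nucleophilic amide, by high dilution plus the ortho placement of both arms on the arene, and by the higher migratory aptitude of the primary alkyl group.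

Step 12
Reactants: 18 2-[(1S,4R)-4-isopropyl-8-methoxy-1,6-dimethyl-1,2,3,4-tetrahydronaphthalen-1-yl]-4,4,5,5-tetramethyl-1,3,2-dioxaborolane
Product: 19 (1S,4R)-4-isopropyl-8-methoxy-1,6-dimethyl-1,2,3,4-tetrahydronaphthalene
Conditions: Bu4NF·3H2O (3 equiv), toluene, rt to 45 °C
Reagents that add atoms: none
Why: In this fluoride-promoted protodeboronation of a tertiary benzylic aryl-dialkyl boronic ester, the fluoride–boronate complex passes a proton from bound water to the face that carried boron, so C1–H should form with retention as (S), cis to the C4 isopropyl group.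

Step 13
Reactants: 19 (1S,4R)-4-isopropyl-8-methoxy-1,6-dimethyl-1,2,3,4-tetrahydronaphthalene (first portion)
Product: 20 (1S,4R)-5-bromo-4-isopropyl-8-methoxy-1,6-dimethyl-1,2,3,4-tetrahydronaphthalene
Conditions: NBS (1.02 equiv), MeCN, 0 °C, dark
Reagents that add atoms: N-bromosuccinimide O=C1CCC(=O)N1Br
Why: Electrophilic aromatic bromination with NBS in a polar solvent is para-selective for anisoles, so C5 (para to the methoxy group) should react in preference to C7, and ionic conditions in the dark spare the benzylic C–H bonds.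

Step 14
Reactants: 19 (1S,4R)-4-isopropyl-8-methoxy-1,6-dimethyl-1,2,3,4-tetrahydronaphthalene (second portion)
Product: 22 [(1S,4R)-4-isopropyl-8-methoxy-1,6-dimethyl-1,2,3,4-tetrahydronaphthalen-7-yl]boronic acid, via 7-lithio-8-methoxycalamenene 21 (not isolated)
Conditions: nBuLi (1.5 equiv), TMEDA (1.5 equiv), Et2O, 0 °C to rt, 6 h; B(OiPr)3 (3 equiv), −78 °C to rt; 1 M HCl
Reagents that add atoms: triisopropyl borate CC(C)OB(OC(C)C)OC(C)C; water O
Why: Directed ortho-metalation followed by borylation should work because C7–H is the only hydrogen ortho to the methoxy group, the C6 methyl group is meta to it and not laterally activated, and the tertiary benzylic C1–H and C4–H are kinetically far less acidic.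

Step 15
Reactants: 20 (1S,4R)-5-bromo-4-isopropyl-8-methoxy-1,6-dimethyl-1,2,3,4-tetrahydronaphthalene; 22 [(1S,4R)-4-isopropyl-8-methoxy-1,6-dimethyl-1,2,3,4-tetrahydronaphthalen-7-yl]boronic acid
Product: 23 (1S,4R,1'S,4'R)-4,4'-diisopropyl-8,8'-dimethoxy-1,1',6,6'-tetramethyl-1,1',2,2',3,3',4,4'-octahydro-7,5'-binaphthalene
Conditions: Pd2(dba)3 (2.5 mol %), SPhos (10 mol %), K3PO4 (3 equiv), toluene/H2O 10:1, 100 °C
Reagents that add atoms: none
Why: Suzuki–Miyaura coupling with a bulky electron-rich dialkylbiarylphosphine, the ligand class known to form tetra-ortho-substituted biaryls, joins C7 of one unit to C5' of the other without touching the four sp3 stereocentres.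

Step 16
Reactants: 23 (1S,4R,1'S,4'R)-4,4'-diisopropyl-8,8'-dimethoxy-1,1',6,6'-tetramethyl-1,1',2,2',3,3',4,4'-octahydro-7,5'-binaphthalene
Product: 24 (1S,4R,1'S,4'R)-4,4'-diisopropyl-1,1',6,6'-tetramethyl-1,1',2,2',3,3',4,4'-octahydro-7,5'-binaphthalene-8,8'-diol (target)
Conditions: BBr3 (4 equiv), CH2Cl2, −78 °C to rt; H2O
Reagents that add atoms: none
Why: Lewis-acid cleavage of aryl methyl ethers with BBr3 frees both phenols, and nothing else in the hydrocarbon framework reacts.

## Compound list

1 | 3,5-dimethoxytoluene | COc1cc(C)cc(OC)c1 | starting material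
2 | N-methoxy-N-methylacetamide | CON(C)C(C)=O | starting material
3 | 2,6-dimethoxy-4-methylphenyllithium | COc1cc(C)cc(OC)c1[Li] | intermediate
4 | 1-(2,6-dimethoxy-4-methylphenyl)ethanone | COc1cc(C)cc(OC)c1C(C)=O | intermediate
5 | 1-(2-hydroxy-6-methoxy-4-methylphenyl)ethanone | COc1cc(C)cc(O)c1C(C)=O | intermediate
6 | 2-acetyl-3-methoxy-5-methylphenyl trifluoromethanesulfonate | COc1cc(C)cc(OS(=O)(=O)C(F)(F)F)c1C(C)=O | intermediate
7 | 2-[(S)-1-hydroxyethyl]-3-methoxy-5-methylphenyl trifluoromethanesulfonate | COc1cc(C)cc(OS(=O)(=O)C(F)(F)F)c1[C@H](C)O | intermediate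
8 | (S)-1-[2-methoxy-4-methyl-6-(trifluoromethylsulfonyloxy)phenyl]ethyl N,N-diisopropylcarbamate | COc1cc(C)cc(OS(=O)(=O)C(F)(F)F)c1[C@H](C)OC(=O)N(C(C)C)C(C)C | intermediate
9 | (S)-1-[2-(5,5-dimethyl-1,3,2-dioxaborinan-2-yl)-6-methoxy-4-methylphenyl]ethyl N,N-diisopropylcarbamate | COc1cc(C)cc(B2OCC(C)(C)CO2)c1[C@H](C)OC(=O)N(C(C)C)C(C)C | intermediate
10 | ethyl (E)-4-methylpent-2-enoate | CCOC(=O)/C=C/C(C)C | starting material
11 | (E)-4-methylpent-2-en-1-ol | OC/C=C/C(C)C | intermediate
12 | diethyl (E)-4-methylpent-2-en-1-yl phosphate | CCOP(=O)(OCC)OC/C=C/C(C)C | intermediate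
13 | (S)-1-{2-methoxy-4-methyl-6-[(S)-4-methylpent-1-en-3-yl]phenyl}ethyl N,N-diisopropylcarbamate | COc1cc(C)cc([C@H](C=C)C(C)C)c1[C@H](C)OC(=O)N(C(C)C)C(C)C | intermediate
14 | pinacolborane | CC1(C)OBOC1(C)C | starting material
15 | (S)-1-{2-methoxy-4-methyl-6-[(R)-4-methyl-1-(4,4,5,5-tetramethyl-1,3,2-dioxaborolan-2-yl)pentan-3-yl]phenyl}ethyl N,N-diisopropylcarbamate (key-step precursor) | COc1cc(C)cc([C@H](CCB2OC(C)(C)C(C)(C)O2)C(C)C)c1[C@H](C)OC(=O)N(C(C)C)C(C)C | intermediate
16 | lithiated carbamate (C1–Li in place of C1–H of 15, retention) | COc1cc(C)cc([C@H](CCB2OC(C)(C)C(C)(C)O2)C(C)C)c1[C@]([Li])(C)OC(=O)N(C(C)C)C(C)C | intermediate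
17 | cyclic boronate complex (lithium salt; seven-membered ring B–C1–C8a–C4a–C4–C3–C2, spiro pinacolate on boron) | [Li+].COc1cc(C)cc2c1[C@](C)(OC(=O)N(C(C)C)C(C)C)[B-]1(OC(C)(C)C(C)(C)O1)CC[C@@H]2C(C)C | intermediate
18 | 2-[(1S,4R)-4-isopropyl-8-methoxy-1,6-dimethyl-1,2,3,4-tetrahydronaphthalen-1-yl]-4,4,5,5-tetramethyl-1,3,2-dioxaborolane (key-step product) | COc1cc(C)cc2c1[C@](C)(B1OC(C)(C)C(C)(C)O1)CC[C@@H]2C(C)C | intermediate
19 | (1S,4R)-4-isopropyl-8-methoxy-1,6-dimethyl-1,2,3,4-tetrahydronaphthalene | COc1cc(C)cc2c1[C@@H](C)CC[C@@H]2C(C)C | intermediate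
20 | (1S,4R)-5-bromo-4-isopropyl-8-methoxy-1,6-dimethyl-1,2,3,4-tetrahydronaphthalene | COc1cc(C)c(Br)c2c1[C@@H](C)CC[C@@H]2C(C)C | intermediate
21 | 7-lithio-8-methoxycalamenene | COc1c([Li])c(C)cc2c1[C@@H](C)CC[C@@H]2C(C)C | intermediate
22 | [(1S,4R)-4-isopropyl-8-methoxy-1,6-dimethyl-1,2,3,4-tetrahydronaphthalen-7-yl]boronic acid | COc1c(B(O)O)c(C)cc2c1[C@@H](C)CC[C@@H]2C(C)C | intermediate
23 | (1S,4R,1'S,4'R)-4,4'-diisopropyl-8,8'-dimethoxy-1,1',6,6'-tetramethyl-1,1',2,2',3,3',4,4'-octahydro-7,5'-binaphthalene | Cc1cc2c(c(OC)c1-c1c(C)cc(OC)c3c1[C@@H](C(C)C)CC[C@@H]3C)[C@@H](C)CC[C@@H]2C(C)C | intermediate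
24 | (1S,4R,1'S,4'R)-4,4'-diisopropyl-1,1',6,6'-tetramethyl-1,1',2,2',3,3',4,4'-octahydro-7,5'-binaphthalene-8,8'-diol | Cc1cc2c(c(O)c1-c1c(C)cc(O)c3c1[C@@H](C(C)C)CC[C@@H]3C)[C@@H](C)CC[C@@H]2C(C)C | target

## Step count

Total step count: 16.
Longest linear sequence: 13 steps (1–6, 9–12, 13 or 14, 15, 16).

## Steps most likely to fail

**Step 11 (key step).**
- The amide may remove C1–H too slowly. That hydrogen is flanked by two ortho substituents and must rotate out of its preferred in-plane position before the ring can acidify it.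
- Capture by the boron of a second molecule, loss of configuration before capture, or oxygen rather than carbon migration may also compete.
- The fallback sets out from 13, skips step 10 and returns at 18, using only known reaction types.
- With no boron in the molecule, the stronger base sBuLi/TMEDA (Et2O, −78 °C) can be used and should give the lithiated alkenyl carbamate F1.
- Adding vinylboronic acid pinacol ester gives the vinyl boronate complex F2, whose vinyl group migrates on warming (intermolecular lithiation–borylation) to give the divinyl tertiary boronate F3.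
- Ring-closing metathesis with the second-generation Grubbs catalyst RuCl2(H2IMes)(PCy3)(=CHPh) in toluene at 80 °C forms the C2=C3 bond of the 1,4-dihydronaphthalene boronate F4.
- Hydrogenation (H2, palladium on carbon, EtOAc) then gives 18.

**Step 9.**
- Boron-to-copper transmetalation and C–C bond formation may be slow, because the aryl group carries a branched ortho substituent and must bond to the isopropyl-bearing carbon.
- Branched-to-linear selectivity or enantiofacial control may erode as a result.
- The fallback forms the C4–isopropyl bond instead of the C4–aryl bond. It sets out from 8, replaces steps 6–10 and returns at 15.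
- (S)-4-Phenyloxazolidin-2-one and acryloyl chloride (LiCl, Et3N, THF) give the acrylimide F5.
- Heck reaction of 8 with F5 (PdCl2(PPh3)2, Et3N, DMF, 90 °C) gives the (E)-enoyl imide F6.
- iPrMgCl/CuBr·SMe2 (THF, −40 °C) adds to the magnesium-chelated imide from the face away from the phenyl group, giving the conjugate adduct F7 with (R)-C4.
- LiBH4 (Et2O, 1 equiv H2O) releases the primary alcohol F8.
- An Appel reaction (iodine, PPh3, imidazole) gives the primary iodide F9.
- Copper-catalysed borylation (B2pin2, CuCl, Xantphos, KOtBu, THF, rt) gives 15.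

**Step 15.**
- Transmetalation and reductive elimination at a palladium centre crowded by four ortho substituents may be slower than protodeboronation of the ortho-methoxy boronic acid and reduction of the bromide.
- The fallback replaces catalysis by ligand coupling on tetravalent lead, directed to the position ortho to a free phenol. It sets out from 19 and 20 and returns at 24.
- BBr3 cleaves 19 to the monomer phenol F10.
- Bromine–lithium exchange on 20 (nBuLi, THF, −78 °C) gives the 5-lithio ether F11, which with B(OiPr)3 and aqueous acid gives the 5-boronic acid F12.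
- Boron–lead exchange (Pb(OAc)4, Hg(OAc)2 cat., CHCl3, 40 °C) gives the aryllead triacetate F13.
- F13 with F10 and pyridine in CHCl3 at 40–60 °C arylates C7 to give the mono-methyl ether dimer F14.
- BBr3 then gives 24.

## Further compounds

F1 | step 11 | lithiated alkenyl carbamate (C1–Li in place of C1–H of 13) | COc1cc(C)cc([C@H](C=C)C(C)C)c1[C@]([Li])(C)OC(=O)N(C(C)C)C(C)C
F2 | step 11 | vinyl boronate complex (lithium salt) | [Li+].COc1cc(C)cc([C@H](C=C)C(C)C)c1[C@](C)(OC(=O)N(C(C)C)C(C)C)[B-]1(C=C)OC(C)(C)C(C)(C)O1
F3 | step 11 | 2-[(S)-2-{2-methoxy-4-methyl-6-[(S)-4-methylpent-1-en-3-yl]phenyl}but-3-en-2-yl]-4,4,5,5-tetramethyl-1,3,2-dioxaborolane | COc1cc(C)cc([C@H](C=C)C(C)C)c1[C@](C)(B1OC(C)(C)C(C)(C)O1)C=C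
F4 | step 11 | 2-[(1S,4S)-4-isopropyl-8-methoxy-1,6-dimethyl-1,4-dihydronaphthalen-1-yl]-4,4,5,5-tetramethyl-1,3,2-dioxaborolane | COc1cc(C)cc2c1[C@](C)(B1OC(C)(C)C(C)(C)O1)C=C[C@@H]2C(C)C
F5 | step 9 | (S)-3-acryloyl-4-phenyloxazolidin-2-one | C=CC(=O)N1[C@@H](c2ccccc2)COC1=O
F6 | step 9 | (S)-1-{2-methoxy-4-methyl-6-[(E)-3-oxo-3-((S)-2-oxo-4-phenyloxazolidin-3-yl)prop-1-enyl]phenyl}ethyl N,N-diisopropylcarbamate | COc1cc(C)cc(/C=C/C(=O)N2[C@@H](c3ccccc3)COC2=O)c1[C@H](C)OC(=O)N(C(C)C)C(C)C
F7 | step 9 | (S)-1-{2-methoxy-4-methyl-6-[(R)-4-methyl-1-oxo-1-((S)-2-oxo-4-phenyloxazolidin-3-yl)pentan-3-yl]phenyl}ethyl N,N-diisopropylcarbamate | COc1cc(C)cc([C@H](CC(=O)N2[C@@H](c3ccccc3)COC2=O)C(C)C)c1[C@H](C)OC(=O)N(C(C)C)C(C)C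
F8 | step 9 | (S)-1-{2-[(R)-1-hydroxy-4-methylpentan-3-yl]-6-methoxy-4-methylphenyl}ethyl N,N-diisopropylcarbamate | COc1cc(C)cc([C@H](CCO)C(C)C)c1[C@H](C)OC(=O)N(C(C)C)C(C)C
F9 | step 9 | (S)-1-{2-[(R)-1-iodo-4-methylpentan-3-yl]-6-methoxy-4-methylphenyl}ethyl N,N-diisopropylcarbamate | COc1cc(C)cc([C@H](CCI)C(C)C)c1[C@H](C)OC(=O)N(C(C)C)C(C)C
F10 | step 15 | (1S,4R)-4-isopropyl-1,6-dimethyl-1,2,3,4-tetrahydronaphthalen-8-ol | Oc1cc(C)cc2c1[C@@H](C)CC[C@@H]2C(C)C
F11 | step 15 | (1S,4R)-4-isopropyl-5-lithio-8-methoxy-1,6-dimethyl-1,2,3,4-tetrahydronaphthalene | COc1cc(C)c([Li])c2c1[C@@H](C)CC[C@@H]2C(C)C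
F12 | step 15 | [(1S,4R)-4-isopropyl-8-methoxy-1,6-dimethyl-1,2,3,4-tetrahydronaphthalen-5-yl]boronic acid | COc1cc(C)c(B(O)O)c2c1[C@@H](C)CC[C@@H]2C(C)C
F13 | step 15 | [(1S,4R)-4-isopropyl-8-methoxy-1,6-dimethyl-1,2,3,4-tetrahydronaphthalen-5-yl]lead triacetate | COc1cc(C)c([Pb](OC(C)=O)(OC(C)=O)OC(C)=O)c2c1[C@@H](C)CC[C@@H]2C(C)C
F14 | step 15 | (1S,4R,1'S,4'R)-4,4'-diisopropyl-8'-methoxy-1,1',6,6'-tetramethyl-1,1',2,2',3,3',4,4'-octahydro-7,5'-binaphthalen-8-ol | Cc1cc2c(c(O)c1-c1c(C)cc(OC)c3c1[C@@H](C(C)C)CC[C@@H]3C)[C@@H](C)CC[C@@H]2C(C)C
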